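**Remarks on the chemistry (assumptions and corrections)**

- Flavan numbering is used for the target and all chromans (O1, C2, C3, C4, C4a, C5–C8, C8a; ring B C1'–C6'). Open-chain compounds are numbered as propane derivatives.
- The key-step precursor is used as its 2-O-benzyl ether (11) and the key-step product as its 3-O-benzyl ether (13). The skeleton, the bond formed and the ring closed are unchanged. The benzyl group keeps the C3 oxygen from sitting free beside the cation or beside the two phenols to be acylated, and it leaves in the final hydrogenolysis at no cost in steps.
- With the spatial arrangement of the target at C2, the 2H-chromene A9 is (2S) and the 3-boryl chroman A7 is (2S,3S) by the CIP rules, because in both the aryl group outranks C3. These descriptors are used below.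

## Structural features

The target is a flavan-3-ol. Benzene ring A is fused to the dihydropyran ring C (O1, C2, C3, C4, C4a, C8a), C2 carries the catechol ring B, and C3 carries a free secondary hydroxyl. C2 and C3 are the only stereocenters; they are adjacent, (2R,3S), with the aryl group and the hydroxyl trans. The oxygens at C5 and C7 of ring A are esterified with 3,4,5-trihydroxybenzoyl (galloyl) groups, while the 3-hydroxyl, the two ring B phenols and the six gallate phenols are free. The aryl esters are active esters and will not survive base, alkoxide or amines for long. The catechol and pyrogallol units oxidize easily in air, and the benzylic C2–O1 bond is sensitive to strong acid. The real difficulty is twofold: securing the trans C2/C3 pair in one absolute sense, and acylating exactly two of the five hydroxyls of the flavan core. The key step exploits C2, which is benzylic to ring B and para to O4', so a cation there is stabilized like a 4-alkoxybenzyl cation. An oxygen of ring A ortho to the C4 attachment is placed to close ring C onto it, and because ring A derives from symmetric phloroglucinol both ortho oxygens are equivalent.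

## Logic of the disconnections

**16 ⇒ 15.** All nine O–CH2Ph bonds are cut (one at O3, two on ring B, six on the gallates). The oxidation-prone, ester-labile polyphenol is then exposed only once, at the end, under neutral reductive conditions. One protecting-group type means one operation. The forward step must spare the two aryl esters and the benzylic C2–O1 bond.

**15 ⇒ 13 + 14.** The two acyl C–O bonds at O5 and O7 are cut. The esters are the most labile bonds and so are made late. This removes two identical C7 units and makes the end convergent. Because 13 has only these two hydroxyls free, the forward step needs complete double acylation but no chemoselectivity.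

**13 ⇒ 11 (through 12).** The O1–C2 bond is cut. C2 is the one carbon whose C–O bond ionizes easily, and cutting there opens ring C to a chain with a single fixed stereocenter and restores three equal protected oxygens on ring A. A ring and a stereocenter disappear, and the configuration at C1 of 11 becomes irrelevant. The forward closure must be trans-selective, must use oxygen and not carbon of ring A, and must be intramolecular; the ring A groups must fall to the same acid while all other groups survive it.

**11 ⇒ 8 + 9 (as 10).** The bond between the carbinol carbon (future C2) and C1' of ring B is cut. Addition of an aryl metal to an aldehyde is the most dependable way to a benzylic carbinol, and no stereocontrol is asked of it. Ring B is split off as a simple aryl halide. The demand is that the α-alkoxy aldehyde does not epimerize before or during the addition.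

**8 ⇒ 7 ⇒ 6.** No skeletal bond is cut. The aldehyde is traced back to an ester, and the O–benzyl bond at the carbinol is cut. The hydroxy ester is the direct product of an epoxide opening, and benzyl is the one group that survives every later step and leaves with the others. The etherification must not racemize the α-hydroxy ester, and the reduction must stop at the aldehyde.

**6 ⇒ 2 + 3.** The aryl–CH2 bond (C4a–C4) is cut. The CH2 carbon is the unsubstituted carbon of a three-carbon epoxide from the chiral pool, whose stereocenter becomes C3. The only fixed stereocenter is therefore bought, and no asymmetric reaction is needed. The aryl metal must open the epoxide at the terminal carbon without adding to the ester, which calls for a soft, copper-mediated nucleophile.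

**2 ⇒ 1.** Three O–CH2OMe bonds are cut. The ethers direct the metalation to the carbon between them and are the acid-labile masks needed in the key step. The forward step must alkylate on oxygen, not carbon, of a very electron-rich triphenol.

## Other disconnections considered

**Alternative 1:** The C2–C3 bond is cut together with the C2–O bond of a trans epoxide.

- Forward step: the ring B benzyl bromide A2 is turned into a sulfonium salt with a chiral sulfide, and its ylide adds to the ring A arylacetaldehyde A1. Closure of the anti betaine would give the trans epoxide A3, (2S,3S). Acid would then unmask ring A, and a phenol would open A3 at the benzylic carbon (6-endo, inversion) to give the 2,3-trans flavan-3-ol.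
- In favor: it is the most convergent plan. The central C–C bond and both stereocenters arise in one step, and the trans relationship is built into the epoxide and does not rest on an equilibrium. It would be about two steps shorter than the chosen route, so it is better on step economy.
- Against: A1 is an enolizable, electron-rich arylacetaldehyde that meets base during ylide formation, so aldol and enolization pathways compete. The 4-alkoxybenzyl sulfonium salt from A2 ionizes easily, and this class of epoxidation is best established for non-enolizable aldehydes. Yield and enantioselectivity at C3 are therefore uncertain, and C3 would rest on reagent control where the chosen route uses a purchased stereocenter.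
- Mechanism: the advantage at C2 is smaller than it looks. Under the acid needed to free ring A, the electron-rich aryl epoxide A3 can open to the same kind of benzylic cation as in step 6, or rearrange by hydride shift, so a clean inversion is not assured.
- Structure: the 3-hydroxyl emerges free next to the ring A phenols, so the acylation would have to be phenol-selective or a protection step added.
- Overall: better in convergence and step count, equal at best in C2 control, weaker in the security of C3.

**Alternative 2:** O1–C2 and C3–C4 are cut at once.

- Forward step: the salicyl alcohol A4 loses water to the ortho-quinone methide A5, a heterodiene (O1=C8a–C4a=C4), which adds the (E)-alkenylboronate A6 in an inverse-demand [4+2] cycloaddition. The boron-bearing carbon, the nucleophilic terminus of a 4-alkoxystyrene, bonds to C4 and the benzylic carbon to O1, giving A7. The E geometry is transferred suprafacially to the 2,3-trans relationship, and oxidation of the C–B bond with retention would deliver the 3-hydroxyl.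
- In favor: two bonds, ring C and both stereocenters arise in one step. The trans relationship is stereospecific, which is better than the conformational preference relied on in step 6. The route would be shorter.
- Against: neither partner is chiral, so the absolute configuration depends entirely on a chiral catalyst (for example a chiral phosphoric acid). That is undemonstrated for this pairing: A5 is stabilized and made less electrophilic by two ring oxygens, and the boryl group lowers the nucleophilicity of A6. A5 may also dimerize or be trapped by A4. Without enantiocontrol the product is racemic.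
- Structure: the cycloadduct carries the 5,7-bis-MOM pattern, and after oxidation it would still need benzylation at O3 and MOM removal to reach 13, which takes back part of the saving.
- Overall: better in relative configuration and step count, worse in absolute configuration, where the chosen plan uses the chiral pool. Mechanistically it is a concerted pericyclic closure against an ionic one.

**Alternative 3:** The C3=C4 bond of a flav-3-ene is cut, and the C3–O bond is added afterwards.

- Forward step: second-generation Grubbs catalyst would join the ortho vinyl group and the allyl ether alkene of the diene A8, giving the (2S)-2H-chromene A9 and ethylene. Hydroboration–oxidation would then place boron at C3, anti to the C2 aryl group, and give the 2,3-trans 3-ol. Both the styrene-type polarization and the inductive effect of the C2–O bond favor boron at C3.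
- In favor: ring-closing metathesis to 2H-chromenes is dependable and tolerant of the ethers. Substrate-controlled hydroboration anti to the aryl group may give a higher trans preference than step 6, a possible advantage. Step count would be about equal.
- Against: the one stereocenter of A8 is a doubly activated (benzylic and allylic) aryl ether of a 4-alkoxyaryl carbinol. Making it enantioenriched (a Mitsunobu reaction, or allylic etherification with [Ir(cod)Cl]2 and a chiral phosphoramidite) and keeping it so is doubtful, since ionization and sigmatropic shifts to the free ortho carbon are open. A9 can also undergo reversible 6π electrocyclic opening of the pyran ring, which would erase C2. Some boron at the benzylic C4 cannot be excluded. As in alternative 2, benzylation at O3 and MOM removal would be needed to reach 13.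
- Overall: equal in step economy and possibly better in trans selectivity, but weaker in the configurational security of C2. The chosen plan fixes C3 first and lets C2 follow it.

Key step: step 6

## Route

Step 1
Reactants: 1 phloroglucinol (benzene-1,3,5-triol)
Product: 2 1,3,5-tris(methoxymethoxy)benzene
Conditions: MOMCl, i-Pr2NEt, DMF, 0 °C → rt
Reagents that add atoms: chloromethyl methyl ether (MOMCl), COCCl
Why: Williamson-type O-alkylation of the three equivalent phenols; the hard, oxocarbenium-like electrophile and an amine base favor O- over C-alkylation, and no selectivity between hydroxyls is needed.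

Step 2
Reactants: 2 1,3,5-tris(methoxymethoxy)benzene; 3 methyl (2S)-oxirane-2-carboxylate (methyl (S)-glycidate)
Product: 6 methyl (2S)-2-hydroxy-3-[2,4,6-tris(methoxymethoxy)phenyl]propanoate, via aryllithium 4 (not isolated), via arylmagnesium bromide 5 (not isolated)
Conditions: n-BuLi, THF, 0 °C; MgBr2·OEt2, 0 °C; CuI (10 mol %), then 3, −40 → −15 °C; aq. NH4Cl
Reagents that add atoms: none
Why: Directed ortho-metalation between two MOM ethers (all three ring positions are equivalent), then copper-catalyzed SN2 opening of the epoxide by the Grignard reagent at the unsubstituted carbon, which should outrun addition to the ester at low temperature. The stereocenter of 3 is not touched, so its (S) configuration passes unchanged into 6 and later becomes C3.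

Step 3
Reactants: 6 methyl (2S)-2-hydroxy-3-[2,4,6-tris(methoxymethoxy)phenyl]propanoate
Product: 7 methyl (2S)-2-(benzyloxy)-3-[2,4,6-tris(methoxymethoxy)phenyl]propanoate
Conditions: BnBr, Ag2O, n-Bu4NI (cat.), CH2Cl2, rt, dark
Reagents that add atoms: benzyl bromide, BrCc1ccccc1
Why: Williamson etherification promoted by Ag2O; no strong base is present, so the α-stereocenter of the hydroxy ester should not racemize and the ester and MOM ethers are untouched.

Step 4
Reactants: 7 methyl (2S)-2-(benzyloxy)-3-[2,4,6-tris(methoxymethoxy)phenyl]propanoate
Product: 8 (2S)-2-(benzyloxy)-3-[2,4,6-tris(methoxymethoxy)phenyl]propanal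
Conditions: i-Bu2AlH (1.1 equiv), CH2Cl2, −78 °C; MeOH, aq. potassium sodium tartrate
Reagents that add atoms: none
Why: Partial reduction of an ester with i-Bu2AlH; the tetrahedral aluminium hemiacetal, held by chelation to the α-benzyloxy oxygen, should persist at −78 °C and release the aldehyde only on work-up. The aldehyde is used at once, without chromatography, to protect the α-stereocenter.

Step 5
Reactants: 8 (2S)-2-(benzyloxy)-3-[2,4,6-tris(methoxymethoxy)phenyl]propanal; 9 4-bromo-1,2-bis(benzyloxy)benzene
Product: 11 (2S)-2-(benzyloxy)-1-[3,4-bis(benzyloxy)phenyl]-3-[2,4,6-tris(methoxymethoxy)phenyl]propan-1-ol as a mixture of C1 epimers, via aryl Grignard reagent 10 (not isolated)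
Conditions: 9, Mg, THF, 40 °C; then 8, THF, −78 → 0 °C; aq. NH4Cl
Reagents that add atoms: none
Why: Grignard addition to an aldehyde; chelation by the α-benzyloxy group should favor the 1,2-syn epimer, but no selectivity is required because both epimers converge in step 6. The C2 center is not touched at low temperature.

Step 6
Reactants: 11 (2S)-2-(benzyloxy)-1-[3,4-bis(benzyloxy)phenyl]-3-[2,4,6-tris(methoxymethoxy)phenyl]propan-1-ol (both C1 epimers)
Product: 13 (2R,3S)-3-(benzyloxy)-2-[3,4-bis(benzyloxy)phenyl]-3,4-dihydro-2H-chromene-5,7-diol (3,3',4'-tri-O-benzyl-(+)-catechin), via triphenol carbinol 12 (not isolated)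
Conditions: HCl (1 M) in MeOH/THF (4:1), 0.01 M, 50 °C
Reagents that add atoms: none
Why: The acid transfers the three MOM groups to methanol and protonates the benzylic hydroxyl (or the methyl ether that methanol forms from it reversibly); loss of water gives a C2 cation delocalized through ring B onto the para benzyloxy oxygen, so both C1 epimers of 11 pass through one planar ion, whatever the order of unmasking and ionization. The closest known reaction type is the acid-mediated cyclization of 1-aryl-3-(2-hydroxyaryl)propane-1,2-diols to 2,3-trans-flavan-3-ols. Ring C closes when an ortho phenol oxygen of ring A adds to this ion in a 6-exo-trig mode (the π bond between C2 and C1' stays exocyclic to the ring being formed); the two ortho oxygens are equivalent, so either gives the same chroman. The new stereocenter C2 is controlled by the fixed C3 center: only the 2,3-trans isomer has the aryl group and the 3-benzyloxy group both equatorial in the chair-like closure and in the product, and because the C2–O1 bond can ionize again under the same acid, the cis epimer is expected to drain to the trans one. The step needs O- over C-alkylation and ring closure over intermolecular capture; the first is secured because no ring A carbon can reach C2 in a ring of workable size, the second by high dilution and by methanol, which holds the ion as a reversible methyl ether. C3 is not benzylic and its oxygen is capped as a benzyl ether, so it neither ionizes nor closes an epoxide, and the (S) configuration introduced with 3 is carried through unchanged.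

Step 7
Reactants: 13 (2R,3S)-3-(benzyloxy)-2-[3,4-bis(benzyloxy)phenyl]-3,4-dihydro-2H-chromene-5,7-diol; 14 3,4,5-tris(benzyloxy)benzoic acid (2.4 equiv)
Product: 15 (2R,3S)-3-(benzyloxy)-2-[3,4-bis(benzyloxy)phenyl]-3,4-dihydro-2H-chromene-5,7-diyl bis[3,4,5-tris(benzyloxy)benzoate]
Conditions: EDC·HCl, DMAP, CH2Cl2, 0 °C → rt
Reagents that add atoms: none
Why: Steglich esterification of the two phenols through the acylpyridinium ion; they are the only free hydroxyls in 13, so exhaustive acylation needs no selectivity, and neither stereocenter is involved.

Step 8
Reactants: 15 (2R,3S)-3-(benzyloxy)-2-[3,4-bis(benzyloxy)phenyl]-3,4-dihydro-2H-chromene-5,7-diyl bis[3,4,5-tris(benzyloxy)benzoate]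
Product: 16 (2R,3S)-2-(3,4-dihydroxyphenyl)-3-hydroxy-3,4-dihydro-2H-chromene-5,7-diyl bis(3,4,5-trihydroxybenzoate) (catechin 5,7-di-O-gallate)
Conditions: H2 (1 atm), Pd(OH)2/C, THF/EtOAc, rt; filtration under argon
Reagents that add atoms: none
Why: Catalytic hydrogenolysis of the nine benzyl ethers (one alkyl, eight aryl) under neutral conditions; the aryl esters are inert to it, the cyclic benzylic C2–O1 ether should cleave far more slowly than the benzyl ethers at 1 atm, and the non-nucleophilic solvent avoids ester exchange.

## Compound list

1 | phloroglucinol (benzene-1,3,5-triol) | Oc1cc(O)cc(O)c1 | starting material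
2 | 1,3,5-tris(methoxymethoxy)benzene | COCOc1cc(OCOC)cc(OCOC)c1 | intermediate
3 | methyl (2S)-oxirane-2-carboxylate (methyl (S)-glycidate) | COC(=O)[C@@H]1CO1 | starting material
4 | [2,4,6-tris(methoxymethoxy)phenyl]lithium | [Li]c1c(OCOC)cc(OCOC)cc1OCOC | intermediate
5 | bromo[2,4,6-tris(methoxymethoxy)phenyl]magnesium | Br[Mg]c1c(OCOC)cc(OCOC)cc1OCOC | intermediate
6 | methyl (2S)-2-hydroxy-3-[2,4,6-tris(methoxymethoxy)phenyl]propanoate | COC(=O)[C@@H](O)Cc1c(OCOC)cc(OCOC)cc1OCOC | intermediate
7 | methyl (2S)-2-(benzyloxy)-3-[2,4,6-tris(methoxymethoxy)phenyl]propanoate | COC(=O)[C@@H](OCc1ccccc1)Cc1c(OCOC)cc(OCOC)cc1OCOC | intermediate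
8 | (2S)-2-(benzyloxy)-3-[2,4,6-tris(methoxymethoxy)phenyl]propanal | O=C[C@@H](OCc1ccccc1)Cc1c(OCOC)cc(OCOC)cc1OCOC | intermediate
9 | 4-bromo-1,2-bis(benzyloxy)benzene | Brc1ccc(OCc2ccccc2)c(OCc2ccccc2)c1 | starting material
10 | [3,4-bis(benzyloxy)phenyl]magnesium bromide | Br[Mg]c1ccc(OCc2ccccc2)c(OCc2ccccc2)c1 | intermediate
11 | (2S)-2-(benzyloxy)-1-[3,4-bis(benzyloxy)phenyl]-3-[2,4,6-tris(methoxymethoxy)phenyl]propan-1-ol, mixture of C1 epimers | OC(c1ccc(OCc2ccccc2)c(OCc2ccccc2)c1)[C@@H](OCc1ccccc1)Cc1c(OCOC)cc(OCOC)cc1OCOC | intermediate
12 | 2-[(2S)-2-(benzyloxy)-3-[3,4-bis(benzyloxy)phenyl]-3-hydroxypropyl]benzene-1,3,5-triol, mixture of carbinol epimers | OC(c1ccc(OCc2ccccc2)c(OCc2ccccc2)c1)[C@@H](OCc1ccccc1)Cc1c(O)cc(O)cc1O | intermediate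
13 | (2R,3S)-3-(benzyloxy)-2-[3,4-bis(benzyloxy)phenyl]-3,4-dihydro-2H-chromene-5,7-diol | Oc1cc(O)c2c(c1)O[C@H](c1ccc(OCc3ccccc3)c(OCc3ccccc3)c1)[C@@H](OCc1ccccc1)C2 | intermediate
14 | 3,4,5-tris(benzyloxy)benzoic acid | OC(=O)c1cc(OCc2ccccc2)c(OCc2ccccc2)c(OCc2ccccc2)c1 | starting material
15 | (2R,3S)-3-(benzyloxy)-2-[3,4-bis(benzyloxy)phenyl]-3,4-dihydro-2H-chromene-5,7-diyl bis[3,4,5-tris(benzyloxy)benzoate] | O=C(Oc1cc(OC(=O)c2cc(OCc3ccccc3)c(OCc3ccccc3)c(OCc3ccccc3)c2)c2c(c1)O[C@H](c1ccc(OCc3ccccc3)c(OCc3ccccc3)c1)[C@@H](OCc1ccccc1)C2)c1cc(OCc2ccccc2)c(OCc2ccccc2)c(OCc2ccccc2)c1 | intermediate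
16 | (2R,3S)-2-(3,4-dihydroxyphenyl)-3-hydroxy-3,4-dihydro-2H-chromene-5,7-diyl bis(3,4,5-trihydroxybenzoate) | O=C(Oc1cc(OC(=O)c2cc(O)c(O)c(O)c2)c2c(c1)O[C@H](c1ccc(O)c(O)c1)[C@@H](O)C2)c1cc(O)c(O)c(O)c1 | target

## Step count and least certain steps

Total step count: 8. Longest linear sequence: 8 steps (1 → 16); 3, 9 and 14 enter as purchased compounds.

**Step 6 (key step).** Three processes may intrude:
- incomplete drainage to the 2,3-trans isomer, if the closure is largely kinetic and the C2–O1 bond of the product re-ionizes too slowly;
- intermolecular C-alkylation of the unmasked, very electron-rich ring A by the cation;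
- loss of the C3 proton from the cation to an enol ether that hydrolyzes to a ketone.

Fallback, from 11 back to 13: the closure is separated from the unmasking. With an aprotic Lewis acid at low temperature and high dilution (BF3·OEt2, CH2Cl2 with a few equivalents of MeOH as trap, −40 °C), the cation should be captured by the ether oxygen of an ortho MOM group. The resulting oxonium ion sheds its methoxymethyl group to the trap and gives (2R,3S)-3-(benzyloxy)-2-[3,4-bis(benzyloxy)phenyl]-5,7-bis(methoxymethoxy)-3,4-dihydro-2H-chromene F1. Ring A is then never a free polyphenol while the cation exists, and the low temperature disfavors proton loss. The two remaining MOM ethers are removed from the closed ring with dilute HCl in MeOH at room temperature to give 13. Any cis epimer would be separated at F1 or 13 and re-equilibrated under acid.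

**Step 2.** The aryl metal may add to the ester in competition with epoxide opening, and transfer of a doubly ortho-substituted aryl group from copper may be slow.

Fallback, from 2 back to 8, using an electrophile with no carbonyl group: 2 is lithiated as before and opens (S)-trityl glycidyl ether (C(c1ccccc1)(c1ccccc1)(c1ccccc1)OC[C@@H]1CO1) under BF3·OEt2 at −78 °C to give (2S)-1-(triphenylmethoxy)-3-[2,4,6-tris(methoxymethoxy)phenyl]propan-2-ol F2. Benzylation of the alkoxide (NaH, BnBr, THF/DMF) gives (2S)-2-(benzyloxy)-1-(triphenylmethoxy)-3-[2,4,6-tris(methoxymethoxy)phenyl]propane F3. Brief treatment with HCO2H/Et2O removes the trityl group to give (2S)-2-(benzyloxy)-3-[2,4,6-tris(methoxymethoxy)phenyl]propan-1-ol F4, and Dess–Martin oxidation gives 8. This costs two more steps.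

**Step 4.** Over-reduction to the primary alcohol may occur if the aluminium hemiacetal collapses before the quench. The α-benzyloxy aldehyde may also epimerize on work-up or under the basic Grignard reagent of step 5.

Fallback, from 7 back to 11, avoiding the aldehyde altogether: 7 is converted with Me(MeO)NH·HCl and i-PrMgCl (THF, −20 °C) into the Weinreb amide (2S)-2-(benzyloxy)-N-methoxy-N-methyl-3-[2,4,6-tris(methoxymethoxy)phenyl]propanamide F5. Addition of 10 gives, through a stable chelated adduct, the ketone (2S)-2-(benzyloxy)-1-[3,4-bis(benzyloxy)phenyl]-3-[2,4,6-tris(methoxymethoxy)phenyl]propan-1-one F6. NaBH4 (MeOH/THF, 0 °C) reduces it to 11 as an epimer mixture, which step 6 accepts. This costs one more step.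

**Step 8.** The hydrogenolysis may stall before all nine benzyl groups are gone, because the polyphenol can poison the catalyst. On long exposure the benzylic C2–O1 bond may open, and the product may oxidize in air during filtration.

Fallback, from 15 directly to 16 without hydrogen or a metal catalyst: Lewis acid debenzylation with BCl3 and pentamethylbenzene as benzyl cation scavenger in CH2Cl2 at −78 °C, quenched cold with MeOH. Aryl esters tolerate this, and the low temperature is kept to spare C2–O1. No new compound is made on the way.

## Further compounds

F1 | step 6 | (2R,3S)-3-(benzyloxy)-2-[3,4-bis(benzyloxy)phenyl]-5,7-bis(methoxymethoxy)-3,4-dihydro-2H-chromene | COCOc1cc(OCOC)c2c(c1)O[C@H](c1ccc(OCc3ccccc3)c(OCc3ccccc3)c1)[C@@H](OCc1ccccc1)C2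
F2 | step 2 | (2S)-1-(triphenylmethoxy)-3-[2,4,6-tris(methoxymethoxy)phenyl]propan-2-ol | c1ccccc1C(c1ccccc1)(c1ccccc1)OC[C@@H](O)Cc1c(OCOC)cc(OCOC)cc1OCOC
F3 | step 2 | (2S)-2-(benzyloxy)-1-(triphenylmethoxy)-3-[2,4,6-tris(methoxymethoxy)phenyl]propane | c1ccccc1C(c1ccccc1)(c1ccccc1)OC[C@@H](OCc1ccccc1)Cc1c(OCOC)cc(OCOC)cc1OCOC
F4 | step 2 | (2S)-2-(benzyloxy)-3-[2,4,6-tris(methoxymethoxy)phenyl]propan-1-ol | OC[C@@H](OCc1ccccc1)Cc1c(OCOC)cc(OCOC)cc1OCOC
F5 | step 4 | (2S)-2-(benzyloxy)-N-methoxy-N-methyl-3-[2,4,6-tris(methoxymethoxy)phenyl]propanamide | CON(C)C(=O)[C@@H](OCc1ccccc1)Cc1c(OCOC)cc(OCOC)cc1OCOC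
F6 | step 4 | (2S)-2-(benzyloxy)-1-[3,4-bis(benzyloxy)phenyl]-3-[2,4,6-tris(methoxymethoxy)phenyl]propan-1-one | O=C(c1ccc(OCc2ccccc2)c(OCc2ccccc2)c1)[C@@H](OCc1ccccc1)Cc1c(OCOC)cc(OCOC)cc1OCOC
F0 | step 8 | none | none
A1 | alternative 1 | 2-[2,4,6-tris(methoxymethoxy)phenyl]acetaldehyde | O=CCc1c(OCOC)cc(OCOC)cc1OCOC
A2 | alternative 1 | 4-(bromomethyl)-1,2-bis(benzyloxy)benzene | BrCc1ccc(OCc2ccccc2)c(OCc2ccccc2)c1
A3 | alternative 1 | (2S,3S)-2-[3,4-bis(benzyloxy)phenyl]-3-[2,4,6-tris(methoxymethoxy)benzyl]oxirane | O1[C@@H](c2ccc(OCc3ccccc3)c(OCc3ccccc3)c2)[C@@H]1Cc1c(OCOC)cc(OCOC)cc1OCOC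
A4 | alternative 2 | 2-(hydroxymethyl)-3,5-bis(methoxymethoxy)phenol | OCc1c(O)cc(OCOC)cc1OCOC
A5 | alternative 2 | 3,5-bis(methoxymethoxy)-6-methylidenecyclohexa-2,4-dien-1-one | C=C1C(=O)C=C(OCOC)C=C1OCOC
A6 | alternative 2 | 2-[(E)-2-[3,4-bis(benzyloxy)phenyl]ethenyl]-4,4,5,5-tetramethyl-1,3,2-dioxaborolane | CC1(C)OB(/C=C/c2ccc(OCc3ccccc3)c(OCc3ccccc3)c2)OC1(C)C
A7 | alternative 2 | (2S,3S)-2-[3,4-bis(benzyloxy)phenyl]-5,7-bis(methoxymethoxy)-3-(4,4,5,5-tetramethyl-1,3,2-dioxaborolan-2-yl)-3,4-dihydro-2H-chromene | COCOc1cc(OCOC)c2c(c1)O[C@H](c1ccc(OCc3ccccc3)c(OCc3ccccc3)c1)[C@@H](B1OC(C)(C)C(C)(C)O1)C2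
A8 | alternative 3 | 1-{[(1S)-1-[3,4-bis(benzyloxy)phenyl]prop-2-en-1-yl]oxy}-2-ethenyl-3,5-bis(methoxymethoxy)benzene | C=Cc1c(OCOC)cc(OCOC)cc1O[C@H](c1ccc(OCc2ccccc2)c(OCc2ccccc2)c1)C=C
A9 | alternative 3 | (2S)-2-[3,4-bis(benzyloxy)phenyl]-5,7-bis(methoxymethoxy)-2H-chromene | COCOc1cc(OCOC)c2c(c1)O[C@H](c1ccc(OCc3ccccc3)c(OCc3ccccc3)c1)C=C2
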